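(The runs are simulated from invented constants, noise included.)

The constants of the four steps were hidden from me, so I began from the readings of the north run, the flask asked about, and from the earlier north-west run, counting everything in fractions of the charge.

common to all: starting material 0.050 M

| flask | coupling partner | second substrate | protic impurity | temperature | remark | time |
|---|---|---|---|---|---|---|
| north | 3 equiv | 1 equiv | 2.5 mM | 25 °C | the very flask that is asked about, followed so far |  |
| north-west | 3 equiv | 1 equiv | 2.5 mM | 20 °C | run made earlier |  |
| flask | 3.00 equiv | 1.00 equiv | 2.50 mM | 25 °C |  | 5.0 min |

| run | time / min | target / % | starting material / % |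
|---|---|---|---|
| north | 0.333 | 16.5 | 80.1 |
| north | 0.667 | 25.1 | 69.1 |
| north | 1.00 | 31.6 | 61.6 |
| north | 2.00 | 36.0 | 52.1 |
| north | 4.00 | 33.0 | 45.9 |
| north-west | 0.333 | 12.6 | 85.6 |
| north-west | 0.667 | 17.6 | 75.7 |
| north-west | 1.00 | 23.4 | 71.4 |
| north-west | 2.00 | 32.9 | 58.5 |
| north-west | 4.00 | 36.6 | 51.4 |

(standard deviation of a reading: 1 percentage point)

- Sunday's: at 5.0 min raise the temperature by 20 K, then wait 10 min
- Friday's: at 5.0 min add coupling partner, 50.0 % of the amount charged, then wait 10 min
- Saturday's: at 5.0 min take out 90 % of the target then present, then wait 10 min
- Thursday's: change nothing and wait 10 min more

- target that was removed still counts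
- steps under discussion: starting material + coupling partner <-> target; second substrate + coupling partner <-> second product; starting material + protic impurity -> quenched substrate; coupling partner + target -> over-reaction product
- additions bring no volume worth counting

- target, in percent of the starting material first charged, at 5.0 min
- what to do for the largest gain in target; "none" if nothing gains more than 2 percentage points (Sunday's / Friday's / Saturday's / Thursday's / none)
- target present, with what was taken out counted in, in percent of the starting material first charged, after Friday's
- target present, with what was taken out counted in, in percent of the starting material first charged, after Saturday's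

My first question was whether the first step in the north run was still moving. Starting material and target together make a pool, 88.1 % at 2.00 min and 78.9 % at 4.00 min, and the target's share of that pool read 0.409 and then 0.418, nearly the same, so I took the two as balanced and the pool as merely leaking.

Next I asked how fast it leaked. The protic impurity can take 5.00 % of the charge, less than the 21.1 % missing, so I laid the continuing loss on over-reaction of the target. If over-reaction takes a fixed fraction of the target each minute, the pool loses that fraction times the share each minute, and a loss proportional to what remains gives a falling exponential: the pool is multiplied by exp(−constant × share × time). The two readings give a pool decay of 0.0551 min⁻¹, and dividing by the share gives the leak constant, the fraction of the target lost per minute, read as 0.132 min⁻¹ with the scatter of those readings, which I treated as a pseudo-first-order constant with partner in excess.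

Then I asked what each choice leaves. For the flask at 5.0 min I reckoned a pool of 74.7 % and a target of 31.2 %. By the same reckoning, waiting on left 18.0 %, whereas taking out 28.1 % and letting the remainder regain its share and leak left 39.3 %, more than waiting. Friday's and Sunday's move the partner and the temperature away from the settings at which I had read the leak constant, so I did not reckon them.

The forecast gave 31 % (29 % to 33 %), 13 % after Friday's (7 % to 22 %) and 39 % after Saturday's (34 % to 45 %), and it chose Saturday's: “the remaining SM re-equilibrates to about 18, then decays to about 11”.

The flask gave 31.8 %, 17.4 % after Friday's and 41.2 % after Saturday's, and Saturday's gained 9.4 percentage points.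

starting material + coupling partner ⇌ target (K = 7.00 M⁻¹, k = 0.0730 M⁻¹ s⁻¹, Ea = 67.0 kJ mol⁻¹, ΔH = 4.00 kJ mol⁻¹); second substrate + coupling partner ⇌ second product (K = 21.0 M⁻¹, k = 0.00510 M⁻¹ s⁻¹, Ea = 69.0 kJ mol⁻¹, ΔH = −47.0 kJ mol⁻¹); starting material + protic impurity → quenched substrate (k = 2.90 M⁻¹ s⁻¹, Ea = 48.0 kJ mol⁻¹); coupling partner + target → over-reaction product (k = 0.0160 M⁻¹ s⁻¹, Ea = 62.0 kJ mol⁻¹); (constants at 25 °C) I then took the neighbour charged with 0.750 equiv of coupling partner, which at 5.0 min kept 71 % of its own charge of partner against 72 % in the flask, so I scaled the leak constant by the charge to 0.0330 min⁻¹. Its share at 5.0 min was 0.154, and with that share held throughout, I reckoned that a pool starting at 95.0 % lost 2.38 % by 5.0 min; that neighbour held 1.66 % of over-reaction product.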